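## Structural features

Target 20 has three rings. Ring A is an enolised 2-acylcyclohexane-1,3,5-trione (C1, C10, C11, C12, C13, C14) with two prenyl groups on C11 and a 3-methylbutanoyl group on C13. Ring B is a cyclohexane (C1–C6) and ring C a cyclopentane (C3, C4, C7, C8, C9). Rings A and B share only the quaternary spiro carbon C1, whereas rings B and C are trans-fused through the neighbouring methines C3 and C4.

There are five stereocentres. C3 and C4 each sit next to a tertiary carbinol: C9 beside C3 (hydroxyl cis to the C2 methylene) and C5 beside C4 (hydroxyl axial on ring B, on the face of H-3). C1 is stereogenic only because its two carbonyl branches differ (C10 beside the diprenylated C11, C14 beside the acylated C13); C14 lies on the same face of ring B as the C5 hydroxyl.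

The fragile groups are the acidic, chelating β-triketone (O- versus C-alkylation, retro-Claisen cleavage), the two prenyl alkenes (acid, oxidants, hydrogenation) and the two tertiary alcohols (elimination; the C5 hydroxyl can add back to C14). The real difficulty is the spiro carbon C1: two almost identical acyl branches must be told apart in a fixed sense relative to four remote stereocentres, on a strained trans-hydrindane with oxygenated quaternary carbons on both sides of the fusion.

The key step uses ring C as a trans-2,3-disubstituted cyclopentanone with C9 as the carbonyl carbon. The C4–C5 and C3–C2 bonds are then the β- and α-bonds of cyclopent-2-enone. The two groups attached (isopropenyl C5=C6 and the malonate carbon C1) are the partners needed later to close ring B and to distinguish C14 from C10 through a lactone to C5.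

## Logic of the disconnections

20 ⇒ 19. Only the O–Si bond at C9 is cut. The C9 hydroxyl is kept masked to the end because, before ring B exists, it could lactonise onto the cis malonate arm, and because it would consume base and acylating agent later. The forward step must remove a tertiary silyl ether without acid strong enough to touch the prenyl groups or the tertiary alcohols.

19 ⇒ 16 + 17. The two C11–CH2 bonds are cut. C11 is the only ring carbon of 16 that still bears enolisable hydrogens, and bringing the prenyl alkenes in last keeps them away from the manganese oxidation, the acetic acid and the hydrogenolysis. The forward step must alkylate on carbon rather than oxygen, twice, and leave the C5 hydroxyl alone.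

16 ⇒ 12 + 13 (through 14 and 15). The C10–C11 and C13–C14 bonds are cut. Ring A is a 1,3,5-tricarbonyl array, i.e. 13 plus two acyl carbons on C1, so the ring and its acyl side chain come from one purchasable diketone. The forward step requires the two acyl carbons on C1 to differ sharply in reactivity and to be fixed in space: C10 as an acyl imidazole, C14 as a lactone tied to the C5 oxygen.

12 ⇒ 11 ⇒ 10. Only the C10 ester is changed. The benzyl ester is chosen so that C10 can be unmasked by hydrogenolysis while the C14 lactone stays closed. This requires that no alkene is present at that stage, which holds once ring B is closed.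

10 ⇒ 9. The C1–C6 bond and the C5–O bond are cut. This reduces the tricycle to a monocyclic cyclopentane carrying a malonate arm and an isopropenyl group, and one oxidative radical cyclisation with lactonisation makes ring B, C5 and C1 together. The forward step must close 6-endo, through a chair with trans ring fusion, and the axial ester must capture C5.

9 ⇒ 8 ⇒ 7. The O–Si bond and then the C9–CH3 bond are cut, leaving a ketone at C9. The gain is a plain 2,3-disubstituted cyclopentanone. The forward addition of methyl must take the face opposite the C2 arm and must not enolise the ketone or attack the esters.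

7 ⇒ 5 + 2 + 4. The C4–C5 and C3–C2 bonds are cut. Both are bonds to the β- and α-carbons of an enone, so three simple components replace a stereodefined cyclopentanone. The forward step needs enantioface control at C4, a regiodefined enolate and trans delivery at C3.

2 ⇒ 1 and 4 ⇒ 3. The C–Mg bond of 2 and the C=CH2 bond of 4 (to formaldehyde) are cut, which reaches purchasable materials. The demands are a Grignard solution in a weakly coordinating ether and a freshly prepared, unpolymerised acceptor.

## Other disconnections considered

Alternative 1: The cut is through C10–C11 and C13–C14, so ring A is the strategic target.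
- Forward step: the terminal carbanion of the dianion of 13 is acylated by acyl imidazole 12, and the central carbanion of the resulting triketone opens the lactone to give the prenyl-free spiro trione A1, which is the same compound as 16.
- In favour: it closes a ring and forms two C–C bonds in one flask, it is convergent, and the lactone template means C1 needs no new control element.
- Against, as the centre of the plan: it creates no new stereocentre, so all five must already be present in the lactone acid, and it does not say how that tricycle is made. It also has its own chemoselectivity questions (attack at C10 before C14, C- versus O-closure).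
- Comparison: in rings formed it is the better step (one against none); in skeletal bonds the two are equal (two each); in stereocontrol it is weaker (none against two, including the absolute configuration). The two are not rivals, since the chosen plan keeps this condensation as step 9. Anchoring the plan upstream settles the absolute configuration and supplies the lactone this step needs.

Alternative 2: The cut is the C3–C9 bond, with hydride added at C4, so ring C is opened to the keto enoate A3.
- Forward step: a chiral copper hydride (from Cu(OAc)2, a bisphosphine and a silane) reduces A3 at C4, and the copper enolate at C3 adds to the tethered methyl ketone to give the cyclopentane hydroxy ester A2.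
- In favour: ring C, C3 and the C9 carbinol arise in one catalytic step. A chelated, chair-like aldol transition state ties the C9 hydroxyl cis to the ester carbon (the future C2). This is a firmer hold on C9 than face selection in a Grignard addition, and on this point the alternative is the better plan. It also needs no stoichiometric organometallic reagent.
- Against: C4 is made by hydride delivery to a β,β-disubstituted enoate. That needs one pure alkene isomer and must match or override the neighbouring silyloxy stereocentre, and the trans C3/C4 relation rests on a kinetic transition state with no thermodynamic safety net. After the step the ester carbon is only C2 and the C4 side chain only a protected secondary alcohol, so C1 and the C5=C6 alkene still cost about five more operations before ring B can close. A3 itself takes several steps, whereas 2, 4 and 5 are at most one step from commerce.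
- Comparison: one ring, one skeletal bond and up to three stereocentres against no ring, two bonds and two stereocentres. It is better on ring count and on C9, worse on bonds formed and on step economy. In mechanism the two are equal in kind (enantioselective copper-mediated conjugate addition followed by enolate capture).

Alternative 3: The cut is the C3–C4 bond across the ring together with the C5–O bond, so rings B and C merge into the nine-membered epoxy alkene A5.
- Forward step: Et2AlCl activates the C3–C9 epoxide, the C4=C5 alkene attacks C3 with inversion, and the C5 cation is captured by the axial ester to give the bridged lactone ester A4.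
- In favour: two rings, one C–C and one C–O bond, C3, C4 and C5 and the differentiation at C1 all arise in one step. The C9 carbinol is carried through from the epoxide oxygen, with no addition to a ketone and no protecting group. A4 corresponds to 10 of the chosen plan. In rings and stereocentres formed per step it is clearly the better key step.
- Against: A5 is a nine-membered (Z,Z)-1,5-diene monoepoxide. Closing a nine-membered ring, and epoxidising one of two similar trisubstituted Z-alkenes selectively and in one absolute sense with no directing group, are both hard. The trans ring fusion depends on which conformer of the medium ring reacts, and nothing in A5 enforces that. Lewis-acid opening of a trisubstituted epoxide can also divert into hydride shift or elimination, and the methyl ester of A4 still has to be cleaved beside the lactone.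
- Comparison: it is more powerful in the key step but less controllable. After the key step it is shorter; before it, longer and less certain. As a source of absolute configuration it is at best the equal of the catalytic conjugate addition.

Key step: step 3

Remark: the spectator esters of the malonate are benzyl instead of methyl, so that the ester left after lactonisation is cleaved by hydrogenolysis beside the lactone; the skeleton and the bonds formed in the key step are unchanged.
Remark: the (R,Sp) antipode of the ferrocenyl diphosphine is written; which antipode leads to the 4R series must be fixed in a trial run, and the other is used if needed.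
Remark: the key-step product is (1S,5R) on its ring carbons, i.e. 3S,4R in the target numbering used throughout, which is what 20 requires; 6-methylheptane-2,4-dione (13) is taken as purchasable.

Step 1
Reactants: 1 2-bromopropene
Product: 2 isopropenylmagnesium bromide (prop-1-en-2-ylmagnesium bromide) as a solution in 2-MeTHF
Conditions: Mg turnings, I2 (cat.), 2-MeTHF, 40 °C; titrated and used the same day
Reagents that add atoms: magnesium, [Mg]
Why: Grignard formation by insertion of magnesium into the alkenyl C–Br bond; 2-MeTHF is used because more strongly coordinating THF tends to erode enantioselectivity in copper-catalysed conjugate additions.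

Step 2
Reactants: 3 dibenzyl propanedioate (dibenzyl malonate)
Product: 4 dibenzyl 2-methylidenepropanedioate
Conditions: (CH2O)n, Cu(OAc)2·H2O (cat.), KOAc, AcOH, 95 °C; short-path distillation at high vacuum, kept cold and used within hours
Reagents that add atoms: formaldehyde (as paraformaldehyde), C=O
Why: Knoevenagel condensation of the malonate with formaldehyde and loss of water; the monomer polymerises readily under anionic conditions and is therefore used fresh.

Step 3
Reactants: 5 cyclopent-2-en-1-one; 2 isopropenylmagnesium bromide; 4 dibenzyl 2-methylidenepropanedioate
Product: 7 dibenzyl 2-{[(1S,5R)-2-oxo-5-(prop-1-en-2-yl)cyclopentyl]methyl}propanedioate (trans), via bromomagnesium enolate 6 (not isolated)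
Conditions: CuBr·SMe2 (5 mol %), (R)-1-[(Sp)-2-(diphenylphosphino)ferrocenyl]ethyldicyclohexylphosphine (6 mol %), t-BuOMe, −78 °C, 2 (1.15 equiv) added slowly; then 4 (1.3 equiv), −78 → −40 °C; aq. NH4Cl
Reagents that add atoms: none
Why: Transmetalation of 2 to the chiral copper bromide–diphosphine complex gives a monovalent alkenylcopper species that binds one face of 5, adds at the β-carbon (C4) to a trivalent copper intermediate and forms the C4–C5 bond by reductive elimination, leaving the regiodefined magnesium enolate 6. The closest known reaction type is the copper/ferrocenyl-diphosphine-catalysed asymmetric conjugate addition of Grignard reagents to cyclic enones, combined with Michael trapping of the metal enolate (three-component coupling). Enolate 6 then adds through C3 to the doubly activated alkene of 4, forming the C3–C2 bond and a stabilised malonate enolate that is protonated on work-up; no ring is closed. C4 (R) is set by the ligand, which selects the enone face. C3 (S) is set by the substrate: the acceptor approaches anti to the new isopropenyl group, and the trans ketone is also the thermodynamic isomer, so any epimerisation at this α-carbon converges on it. The step needs 1,4- over 1,2-addition (copper catalysis, slow addition at −78 °C in a weakly coordinating ether), no equilibration of 6 towards C8 (fast trapping at low temperature by a very reactive acceptor) and a single Michael addition (near-stoichiometric 4; the malonate enolate formed is a weaker nucleophile than 6).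

Step 4
Reactants: 7 dibenzyl 2-{[(1S,5R)-2-oxo-5-(prop-1-en-2-yl)cyclopentyl]methyl}propanedioate
Product: 8 dibenzyl 2-{[(1S,2R,5R)-2-hydroxy-2-methyl-5-(prop-1-en-2-yl)cyclopentyl]methyl}propanedioate (hydroxyl cis to the malonate arm)
Conditions: MeMgBr (3 equiv), anhydrous CeCl3 (3 equiv), THF, −78 °C; aq. NH4Cl
Reagents that add atoms: methylmagnesium bromide, C[Mg]Br
Why: Organocerium 1,2-addition (Imamoto conditions), which adds to the ketone without enolising it. The first equivalent turns the malonate into its enolate, which masks both esters and enlarges the C3 substituent, so methyl should enter anti to the C2 arm and leave the C9 hydroxyl cis to C2 (9R).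

Step 5
Reactants: 8 dibenzyl 2-{[(1S,2R,5R)-2-hydroxy-2-methyl-5-(prop-1-en-2-yl)cyclopentyl]methyl}propanedioate
Product: 9 dibenzyl 2-{[(1S,2R,5R)-2-methyl-5-(prop-1-en-2-yl)-2-(triethylsilyloxy)cyclopentyl]methyl}propanedioate
Conditions: Et3SiOTf, 2,6-lutidine, CH2Cl2, −78 → 0 °C
Reagents that add atoms: triethylsilyl trifluoromethanesulfonate, CC[Si](CC)(CC)OS(=O)(=O)C(F)(F)F
Why: Silylation of a hindered tertiary alcohol with a silyl triflate. The ether prevents δ-lactonisation of the C9 hydroxyl onto the cis malonate arm, which would make ring B impossible, and masks the alcohol in the later basic and acylating steps.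

Step 6
Reactants: 9 dibenzyl 2-{[(1S,2R,5R)-2-methyl-5-(prop-1-en-2-yl)-2-(triethylsilyloxy)cyclopentyl]methyl}propanedioate
Product: 10 benzyl ester of the tricyclic lactone acid (1S,3S,4R,5S,9R): ring B (C1–C6) trans-fused to ring C at C3/C4; γ-lactone bridge C1–C14(=O)–O–C5 on the face of H-3; benzyl ester C10 equatorial on C1; methyl on C5; methyl and triethylsilyloxy on C9
Conditions: Mn(OAc)3·2H2O (2.3 equiv), NaOAc, degassed AcOH, 50 °C
Reagents that add atoms: none
Why: Oxidative free-radical cyclisation of the Snider type: trivalent manganese generates the malonyl radical, which closes ring B 6-endo-trig on the CH2 terminus (C6) of the isopropenyl group through a chair with the C3 and C4 ring bonds equatorial (5-exo closure would give a trans-fused bicyclo[3.3.0]octane). The tertiary C5 radical is oxidised to the cation and captured by the carbonyl oxygen of the axial ester with loss of benzyl acetate. Only the ester on the face of H-3 can reach C5, so C5 (oxygen axial) and C1 (axial branch becomes lactone C14, equatorial branch stays ester C10) are set together by the locked trans-fused chair.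

Step 7
Reactants: 10 benzyl ester of the tricyclic lactone acid
Product: 11 tricyclic lactone carboxylic acid (free acid at C10; (1S,3S,4R,5S,9R); C9 triethylsilyl ether)
Conditions: H2 (1 atm), 10% Pd/C, EtOAc, rt
Reagents that add atoms: none
Why: Hydrogenolysis of the benzyl ester under neutral conditions; no alkene remains at this stage, and the lactone and the tertiary silyl ether are inert in EtOAc.

Step 8
Reactants: 11 tricyclic lactone carboxylic acid
Product: 12 acyl imidazole of 11 (imidazol-1-yl ketone at C10)
Conditions: 1,1'-carbonyldiimidazole, THF, rt → 40 °C; evaporated and used crude
Reagents that add atoms: 1,1'-carbonyldiimidazole, O=C(n1ccnc1)n1ccnc1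
Why: Staab activation of the acid as its acyl imidazole with loss of CO2. The acid has no α-hydrogen, so neither ketene formation nor epimerisation is possible, and C10 becomes far more electrophilic than the lactone carbonyl C14.

Step 9
Reactants: 12 acyl imidazole of 11; 13 6-methylheptane-2,4-dione
Product: 16 prenyl-free spiro trione (ring A closed; C11 unsubstituted; C5 hydroxyl free; C9 triethylsilyl ether), via dilithium diketone dianion 14 (not isolated), via open-chain lactone triketone 15 (not isolated)
Conditions: 13 (2.5 equiv), LiN(i-Pr)2 (5.1 equiv), THF, −78 → 0 °C; 12 in THF, −78 °C → rt, then 40 °C; cold dilute HCl to pH 3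
Reagents that add atoms: none
Why: Harris-type acylation of the 1,3-diketone dianion 14 at its terminal (methyl) carbon by the acyl imidazole forms C10–C11 and gives 15. The enolate of 15 then attacks the lactone carbonyl through its central carbon in a 6-exo-trig Claisen (Dieckmann-type) closure, forming C13–C14 and freeing the C5 alkoxide; the β-triketone enolate is the thermodynamic sink. C1 keeps its configuration because the lactone has already told its two carbonyl branches apart.

Step 10
Reactants: 16 prenyl-free spiro trione; 17 1-bromo-3-methylbut-2-ene (prenyl bromide)
Product: 19 C11-diprenyl spiro trione (C9 hydroxyl as triethylsilyl ether), via C11-monoprenyl trione 18 (not isolated)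
Conditions: 17 (3 equiv), NaOMe (3.5 equiv), MeOH, 0 °C → rt; aq. NaH2PO4
Reagents that add atoms: none
Why: C-alkylation of the vinylogous-acid dianion at C11, the only ring carbon still bearing enolisable hydrogens, in a protic medium that disfavours O-alkylation, as in the exhaustive C-alkylation of acylphloroglucinols. The second prenylation follows through 18, and no stereocentre is formed because the two groups are identical.

Step 11
Reactants: 19 C11-diprenyl spiro trione
Product: 20 CNP0198642.2 ((1S,3S,4R,5S,9R), free C5 and C9 hydroxyls)
Conditions: HF·pyridine, pyridine, THF, 0 °C → rt
Reagents that add atoms: none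
Why: Fluoride-mediated cleavage of the tertiary triethylsilyl ether under buffered conditions that should leave the prenyl alkenes, the enolised triketone and both tertiary alcohols untouched.

## Compound list

1 | 2-bromopropene | CC(Br)=C | starting material
2 | isopropenylmagnesium bromide | CC(=C)[Mg]Br | intermediate
3 | dibenzyl propanedioate | O=C(CC(=O)OCc1ccccc1)OCc1ccccc1 | starting material
4 | dibenzyl 2-methylidenepropanedioate | C=C(C(=O)OCc1ccccc1)C(=O)OCc1ccccc1 | intermediate
5 | cyclopent-2-en-1-one | O=C1C=CCC1 | starting material
6 | bromomagnesium (3R)-3-(prop-1-en-2-yl)cyclopent-1-en-1-olate | Br[Mg]OC1=C[C@@H](CC1)C(C)=C | intermediate (not isolated)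
7 | dibenzyl 2-{[(1S,5R)-2-oxo-5-(prop-1-en-2-yl)cyclopentyl]methyl}propanedioate | O=C(OCc1ccccc1)C(C[C@H]1[C@@H](CCC1=O)C(C)=C)C(=O)OCc1ccccc1 | intermediate
8 | dibenzyl 2-{[(1S,2R,5R)-2-hydroxy-2-methyl-5-(prop-1-en-2-yl)cyclopentyl]methyl}propanedioate | O=C(OCc1ccccc1)C(C[C@H]1[C@@H](CC[C@@]1(C)O)C(C)=C)C(=O)OCc1ccccc1 | intermediate
9 | dibenzyl 2-{[(1S,2R,5R)-2-methyl-5-(prop-1-en-2-yl)-2-(triethylsilyloxy)cyclopentyl]methyl}propanedioate | O=C(OCc1ccccc1)C(C[C@H]1[C@@H](CC[C@@]1(C)O[Si](CC)(CC)CC)C(C)=C)C(=O)OCc1ccccc1 | intermediate
10 | benzyl ester of the tricyclic lactone acid (lactone C14 to O-5, ester C10, C9 triethylsilyl ether) | O=C(OCc1ccccc1)[C@@]12C[C@H]3[C@@H](CC[C@@]3(C)O[Si](CC)(CC)CC)[C@@](C)(OC1=O)C2 | intermediate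
11 | tricyclic lactone carboxylic acid | OC(=O)[C@@]12C[C@H]3[C@@H](CC[C@@]3(C)O[Si](CC)(CC)CC)[C@@](C)(OC1=O)C2 | intermediate
12 | acyl imidazole of the tricyclic lactone acid | O=C(n4ccnc4)[C@@]12C[C@H]3[C@@H](CC[C@@]3(C)O[Si](CC)(CC)CC)[C@@](C)(OC1=O)C2 | intermediate
13 | 6-methylheptane-2,4-dione | CC(=O)CC(=O)CC(C)C | starting material
14 | dilithium dianion of 6-methylheptane-2,4-dione | [Li+].[Li+].[CH2-]C(=O)[CH-]C(=O)CC(C)C | intermediate (not isolated)
15 | open-chain lactone triketone (C10–C11 formed, lactone intact) | CC(C)CC(=O)CC(=O)CC(=O)[C@@]12C[C@H]3[C@@H](CC[C@@]3(C)O[Si](CC)(CC)CC)[C@@](C)(OC1=O)C2 | intermediate (not isolated)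
16 | prenyl-free spiro trione, C9 triethylsilyl ether | CC(C)CC(=O)C1=C(O)C=C(O)[C@@]2(C[C@H]3[C@@H](CC[C@@]3(C)O[Si](CC)(CC)CC)[C@@](C)(O)C2)C1=O | intermediate
17 | 1-bromo-3-methylbut-2-ene | CC(C)=CCBr | starting material
18 | C11-monoprenyl spiro trione, C9 triethylsilyl ether | CC(C)CC(=O)C1=C(O)C(CC=C(C)C)=C(O)[C@@]2(C[C@H]3[C@@H](CC[C@@]3(C)O[Si](CC)(CC)CC)[C@@](C)(O)C2)C1=O | intermediate (not isolated)
19 | C11-diprenyl spiro trione, C9 triethylsilyl ether | CC(C)=CCC1(CC=C(C)C)C(=O)[C@@]2(C[C@H]3[C@@H](CC[C@@]3(C)O[Si](CC)(CC)CC)[C@@](C)(O)C2)C(=O)C(C(=O)CC(C)C)=C1O | intermediate
20 | CNP0198642.2 | CC(C)=CCC1(CC=C(C)C)C(=O)[C@@]2(C[C@H]3[C@@H](CC[C@@]3(C)O)[C@@](C)(O)C2)C(=O)C(C(=O)CC(C)C)=C1O | target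

## Step count and least certain steps

Total step count: 11. Longest linear sequence: 10 steps (1 → 2 → 7 → 8 → 9 → 10 → 11 → 12 → 16 → 19 → 20); step 2 is the only side branch.

Step 3 (key step). The most likely failure is poor enantioface discrimination together with competing 1,2-addition, because an alkenyl Grignard reagent transfers faster and with less ligand control than the alkyl reagents for which this catalyst class is best established. Anionic oligomerisation of 4 by the product enolate is the second concern. The fallback replaces catalyst control by substrate control; it sets out from 2 and 4 and returns to the route at 7. Copper-catalysed addition of 2 (CuBr·SMe2, THF, −78 °C) to purchased (S)-4-(tert-butyldimethylsilyloxy)cyclopent-2-en-1-one F1 should place the isopropenyl group trans to the silyloxy group, and trapping of the enolate with 4 should give the all-trans silyloxy adduct F2 (Noyori-type three-component coupling). Loss of tert-butyldimethylsilanol under the mildly acidic conditions used for prostaglandin E to A conversions gives the cyclopentenone F3, and conjugate reduction with [(Ph3P)CuH]6 returns 7 with C3 and C4 untouched.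

Step 4. The most likely failure is poor facial selectivity at C9. The methyl nucleophile is small, and the face it must take (anti to the C2 arm) is the face that carries the isopropenyl group on C4; enolisation is the lesser risk. The fallback uses a much bulkier one-carbon nucleophile in two operations, setting out from 7 and returning at 8. (Phenylselanyl)methyllithium (from bis(phenylselanyl)methane and n-BuLi, THF, −78 °C) should add anti to the C2 arm to give the β-hydroxy selenide F4, and Bu3SnH with azobisisobutyronitrile (toluene, 80 °C) cleaves the C–Se bond to leave the methyl group.

Step 6. The most likely failure is diversion of the tertiary C5 radical or cation into alkenes by proton loss instead of lactonisation; partial loss of the silyl ether in warm acetic acid before ring closure is a further risk. The fallback replaces metal oxidation by halogen-atom transfer, setting out from 9 and returning at 10. Bromination of the malonate (NaH, N-bromosuccinimide, THF, 0 °C) gives the bromomalonate F5. Bromine-atom-transfer radical cyclisation (CuBr with tris(2-pyridylmethyl)amine, or (Bu3Sn)2 with light) gives the tertiary bromide F6 as both C5 epimers. Its ionisation on warming in a polar solvent is intercepted by the axial ester with loss of benzyl bromide.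

Step 9. The most likely failure is incomplete or misdirected condensation: proton transfer from the acidic triketone quenches the dianion, the hindered acyl imidazole may react slowly enough for the lactone to compete, and the final closure may stop at an O-acylated enol lactone. The fallback uses a neutral dianion equivalent and a stepwise closure; it sets out from 11 and 13 and returns at 16. Acid 11 is converted with 1-chloro-N,N,2-trimethylprop-1-en-1-amine (CH2Cl2) into the acid chloride F7. Dianion 14, made from 13, is silylated with Me3SiCl to the bis(trimethylsilyl) dienol ether F8. F8 is acylated at its terminal carbon by F7 (CH2Cl2, −78 → 20 °C, Me3SiOTf cat.) to give 15, which is now isolated and closed to 16 in a separate Dieckmann-type step (NaH, THF).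

Step 10. The most likely failure is O-alkylation or an incomplete second alkylation, because the enolate is ambident and the second prenyl group must enter a neopentyl-like position between two carbonyls. The fallback is allylation followed by metathesis, setting out from 16 and returning at 19. Double Tsuji–Trost allylation with allyl methyl carbonate and Pd(PPh3)4 (THF, rt; a zerovalent palladium catalyst that favours C-allylation of soft 1,3-dicarbonyl enolates) gives the C11-diallyl trione F9. Cross-metathesis with 2-methylbut-2-ene (second-generation Grubbs catalyst, CH2Cl2, 40 °C) converts both allyl groups into prenyl groups.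

## Further compounds

F1 | step 3 | (S)-4-(tert-butyldimethylsilyloxy)cyclopent-2-en-1-one | O=C1C=C[C@@H](O[Si](C)(C)C(C)(C)C)C1
F2 | step 3 | dibenzyl 2-{[3-(tert-butyldimethylsilyloxy)-5-oxo-2-(prop-1-en-2-yl)cyclopentyl]methyl}propanedioate (all-trans) | O=C(OCc1ccccc1)C(C[C@H]1[C@@H]([C@@H](O[Si](C)(C)C(C)(C)C)CC1=O)C(C)=C)C(=O)OCc1ccccc1
F3 | step 3 | dibenzyl 2-{[2-oxo-5-(prop-1-en-2-yl)cyclopent-3-en-1-yl]methyl}propanedioate (trans) | O=C(OCc1ccccc1)C(C[C@H]1[C@@H](C=CC1=O)C(C)=C)C(=O)OCc1ccccc1
F4 | step 4 | dibenzyl 2-{[2-hydroxy-2-[(phenylselanyl)methyl]-5-(prop-1-en-2-yl)cyclopentyl]methyl}propanedioate (hydroxyl cis to the malonate arm) | O=C(OCc1ccccc1)C(C[C@H]1[C@@H](CC[C@@]1(C[Se]c1ccccc1)O)C(C)=C)C(=O)OCc1ccccc1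
F5 | step 6 | dibenzyl 2-bromo-2-{[(1S,2R,5R)-2-methyl-5-(prop-1-en-2-yl)-2-(triethylsilyloxy)cyclopentyl]methyl}propanedioate | O=C(OCc1ccccc1)C(Br)(C[C@H]1[C@@H](CC[C@@]1(C)O[Si](CC)(CC)CC)C(C)=C)C(=O)OCc1ccccc1
F6 | step 6 | bicyclic C5 tertiary bromide with geminal dibenzyl esters on C1 (both C5 epimers) | O=C(OCc1ccccc1)C1(C(=O)OCc2ccccc2)C[C@H]2[C@@H](CC[C@@]2(C)O[Si](CC)(CC)CC)C(C)(Br)C1
F7 | step 9 | acid chloride of the tricyclic lactone acid | O=C(Cl)[C@@]12C[C@H]3[C@@H](CC[C@@]3(C)O[Si](CC)(CC)CC)[C@@](C)(OC1=O)C2
F8 | step 9 | (3Z)-6-methyl-2,4-bis(trimethylsilyloxy)hepta-1,3-diene | C=C(O[Si](C)(C)C)/C=C(\O[Si](C)(C)C)CC(C)C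
F9 | step 10 | C11-diallyl spiro trione, C9 triethylsilyl ether | C=CCC1(CC=C)C(=O)[C@@]2(C[C@H]3[C@@H](CC[C@@]3(C)O[Si](CC)(CC)CC)[C@@](C)(O)C2)C(=O)C(C(=O)CC(C)C)=C1O
A1 | alternative 1 | prenyl-free spiro trione, C9 triethylsilyl ether (identical with 16) | CC(C)CC(=O)C1=C(O)C=C(O)[C@@]2(C[C@H]3[C@@H](CC[C@@]3(C)O[Si](CC)(CC)CC)[C@@](C)(O)C2)C1=O
A2 | alternative 2 | methyl (1S,2R)-2-hydroxy-2-methyl-5-[1-(tert-butyldimethylsilyloxy)ethyl]cyclopentane-1-carboxylate (hydroxyl and ester cis; C5 and the side-chain carbinol left open) | COC(=O)[C@H]1C(CC[C@@]1(C)O)C(C)O[Si](C)(C)C(C)(C)C
A3 | alternative 2 | methyl (E)-3-[1-(tert-butyldimethylsilyloxy)ethyl]-6-oxohept-2-enoate (silyloxy carbon left open) | COC(=O)/C=C(\CCC(C)=O)C(C)O[Si](C)(C)C(C)(C)C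
A4 | alternative 3 | methyl ester of the tricyclic lactone acid with free C9 hydroxyl | COC(=O)[C@@]2(C[C@H]3[C@@H](CC[C@@]3(C)O)[C@@](C)(O4)C2)C4=O
A5 | alternative 3 | dimethyl (Z)-1,5-dimethyl-10-oxabicyclo[7.1.0]dec-4-ene-7,7-dicarboxylate (cis-epoxide) | COC(=O)C1(C(=O)OC)C[C@@H]2O[C@]2(C)CC/C=C(C)\C1
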